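The route opens a bridged bicyclo[2.2.2]octene into the cis-fused A/B decalin. The feature exploited is the quaternary, methyl-bearing C10 lying between the cis ring-fusion carbon C5 and the tetrasubstituted C8=C9 alkene of ring B, with the C4 gem-dimethyl group in ring A. An anionic oxy-Cope rearrangement of a resolved, mesitol-derived 2-vinylbicyclo[2.2.2]oct-5-en-2-ol forms C1–C10, breaks C3–C8, closes ring A and sets C10 in one operation, leaving a C3 ketone. The precursor already carries all four methyls and a silyloxyethyl arm (C11–C12). Deoxygenation, a Horner–Wadsworth–Emmons olefination and a late Stille coupling then complete the hydroxymethyl dienyl butenolide.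

Key step: step 9

Remark on numbering and stereochemistry: phenols, dienones and bicyclo[2.2.2]octenes are numbered systematically; from step 9 on, labdane-type numbering is used (C1–C10 decalin, C11/C12 linker, C13 the hydroxymethyl-bearing alkene carbon, C14–C16 the diene carbons towards the butenolide). The target's ring fusion is cis (H5 and the C10 methyl on the same face), descriptors (4aR,8aS) in naphthalene numbering.

Remark on the precursor design: the ketone is resolved before vinylation so that the rearrangement substrate is a single enantiomer. The side-chain oxygen is carried as a TBS ether that survives the basic key step and is shed during the deoxygenation.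

**Step 1**
Reactants: 1 2,4,6-trimethylphenol (mesitol)
Product: 2 3-bromo-2,4,6-trimethylphenol
Conditions: Br2 (1.0 equiv), AcOH, 15 °C → rt
Reagents that add atoms: bromine, BrBr
Why: Electrophilic aromatic bromination: both ortho positions and the para position carry methyl groups, so bromine ends up at the only free ring carbon (C3), and any ipso-bromodienone formed first rearranges to the same phenol under the HBr released.

**Step 2**
Reactants: 2 3-bromo-2,4,6-trimethylphenol; 3 ethylene oxide
Product: 5 3-(2-hydroxyethyl)-2,4,6-trimethylphenol, via aryllithium phenoxide 4 (not isolated)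
Conditions: t-BuLi (3.1 equiv), THF, −78 °C; ethylene oxide (3 equiv), −78 → 0 °C; aq NH4Cl
Reagents that add atoms: none
Why: Bromine–lithium exchange followed by epoxide opening: the first equivalent of t-BuLi removes the phenol proton, two more effect the exchange, and aryllithium 4 opens oxirane at carbon to install the two-carbon arm that becomes C11–C12.

**Step 3**
Reactants: 5 3-(2-hydroxyethyl)-2,4,6-trimethylphenol
Product: 6 3-[2-(tert-butyldimethylsilyloxy)ethyl]-2,4,6-trimethylphenol
Conditions: TBSCl (1.05 equiv), imidazole, CH2Cl2, 0 °C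
Reagents that add atoms: tert-butyldimethylsilyl chloride, CC(C)(C)[Si](C)(C)Cl
Why: Chemoselective silyl ether formation: the primary alcohol should be silylated much faster than the phenol, which is shielded by its two ortho methyl groups.

**Step 4**
Reactants: 6 3-[2-(tert-butyldimethylsilyloxy)ethyl]-2,4,6-trimethylphenol
Product: 7 3-[2-(tert-butyldimethylsilyloxy)ethyl]-2,4,6,6-tetramethylcyclohexa-2,4-dien-1-one
Conditions: n-BuLi (1.0 equiv), toluene, 0 °C → rt; MeI (10 equiv), sealed tube, 110 °C
Reagents that add atoms: iodomethane, CI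
Why: Alkylative dearomatisation by ortho C-methylation of a lithium phenoxide: in toluene the tight, aggregated ion pair disfavours O-alkylation and steers iodomethane to an ortho carbon, and the ortho carbon next to the ring C–H (C6) is less crowded than the one next to the side chain (C2), so the 6,6-dimethyl-2,4-dienone should be the main C-alkylated product, to be separated from the aryl methyl ether and isomeric dienones.

**Step 5**
Reactants: 7 3-[2-(tert-butyldimethylsilyloxy)ethyl]-2,4,6,6-tetramethylcyclohexa-2,4-dien-1-one; 8 phenyl vinyl sulfone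
Product: 9 racemic 7-(phenylsulfonyl)-6-[2-(tert-butyldimethylsilyloxy)ethyl]-1,3,3,5-tetramethylbicyclo[2.2.2]oct-5-en-2-one (isomer mixture)
Conditions: 8 (3 equiv), BHT (cat.), xylene, 140 °C, sealed tube
Reagents that add atoms: none
Why: Diels–Alder cycloaddition of the cyclohexa-2,4-dienone (diene termini C2 and C5) with phenyl vinyl sulfone as an ethylene equivalent: the dienone has a mirror plane, so the bicyclo[2.2.2]octenone is racemic, and the regio- and endo/exo isomers need no separation because the sulfonyl group is removed in step 6.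

**Step 6**
Reactants: 9 racemic sulfonyl cycloadduct (isomer mixture)
Product: 10 racemic 6-[2-(tert-butyldimethylsilyloxy)ethyl]-1,3,3,5-tetramethylbicyclo[2.2.2]oct-5-en-2-one
Conditions: Na(Hg) (6%), Na2HPO4, MeOH–THF, −20 °C
Reagents that add atoms: none
Why: Reductive desulfonylation by electron transfer from buffered sodium amalgam: the C–S bond is cleaved and the carbon protonated by methanol, while the non-enolisable, doubly neopentyl ketone and the tetrasubstituted alkene should be left alone at low temperature.

**Step 7**
Reactants: 10 racemic bicyclo[2.2.2]octenone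
Product: 11 (1R,4S)-6-[2-(tert-butyldimethylsilyloxy)ethyl]-1,3,3,5-tetramethylbicyclo[2.2.2]oct-5-en-2-one
Conditions: preparative chiral SFC (amylose-based stationary phase, CO2/i-PrOH)
Reagents that add atoms: none
Why: Resolution by preparative chromatography on a chiral stationary phase: the ketone has no acidic or basic handle, so the enantiomers are separated directly, and the (1R,4S)-enantiomer, whose absolute configuration is to be secured by VCD or an X-ray structure of a heavy-atom derivative, supplies the bridgehead that becomes C5.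

**Step 8**
Reactants: 11 (1R,4S)-bicyclo[2.2.2]octenone; 12 vinylmagnesium bromide
Product: 13 (1R,2S,4S)-2-ethenyl-6-[2-(tert-butyldimethylsilyloxy)ethyl]-1,3,3,5-tetramethylbicyclo[2.2.2]oct-5-en-2-ol (vinyl syn to the C5=C6 bridge)
Conditions: CeCl3 (anhydrous, 1.5 equiv), 12 (3 equiv), THF, −78 → 0 °C; aq NH4Cl
Reagents that add atoms: none
Why: 1,2-Addition of a vinylcerium reagent (Grignard/CeCl3) to a non-enolisable ketone: attack should come from the face of C2 (bicycle numbering) that looks onto the sp2 carbons of the C5=C6 bridge, since the opposite face is blocked by the inward hydrogens of the C7–C8 bridge, which sets C2 as (S) with the vinyl group syn to the alkene.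

**Step 9**
Reactants: 13 (1R,2S,4S)-vinyl carbinol
Product: 16 (4aS,8aS)-5-[2-(tert-butyldimethylsilyloxy)ethyl]-1,1,4a,6-tetramethyl-3,4,4a,7,8,8a-hexahydronaphthalen-2(1H)-one (cis-fused), via potassium alkoxide 14 (not isolated), via potassium enolate 15 (not isolated)
Conditions: KH (1.5 equiv), 18-crown-6 (1.5 equiv), THF, 0 → 50 °C; aq NH4Cl at −78 °C
Reagents that add atoms: none
Why: Deprotonation gives potassium alkoxide 14, whose crown-separated oxyanion weakens the adjacent C3–C8 bond, so that the 1,5-diene C1=C2–C3–C8–C9=C10 undergoes a concerted suprafacial [3,3]-sigmatropic shift through the boat-like transition state imposed by the cage, breaking C3–C8, forming C1–C10 and giving the C2=C3 enolate 15, which is protonated on work-up. The closest known reaction type is the anionic oxy-Cope rearrangement of 2-vinylbicyclo[2.2.2]oct-5-en-2-ols to cis-fused octalones. Ring A (C1–C2–C3–C4–C5–C10) is closed by this sigmatropic bond formation between the vinyl terminus and the alkene carbon while the former carbinol bridge is released from C8, so the bridged bicycle becomes the fused decalin. The new stereocentre C10 is controlled by the cage: the vinyl group is tied through C3–C4 to the bridgehead that becomes C5 and can reach C10 only on the face of ring B that carries the C4–C5 bond, so C1 and C4 end up cis on ring B and the C10 methyl is cis to H5. The step needs the [3,3] pathway to win over a [1,3] shift and over simple fragmentation, and it needs the vinyl group syn to the alkene; the rigid boat geometry and the low temperature allowed by the alkoxide favour the former, and step 8 fixed the latter.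

**Step 10**
Reactants: 16 (4aS,8aS)-octalone
Product: 18 2-[(4aR,8aS)-2,5,5,8a-tetramethyl-3,4,4a,5,6,7,8,8a-octahydronaphthalen-1-yl]ethan-1-ol, via hydrazone 17 (not isolated)
Conditions: N2H4·H2O, KOH, diethylene glycol, 130 °C, then 205 °C (water distilled off)
Reagents that add atoms: none
Why: Wolff–Kishner reduction under Huang–Minlon conditions: the C3 hydrazone 17 loses dinitrogen in hot KOH to leave a methylene group, neither C5 nor C10 is alpha to the carbonyl so the cis ring fusion cannot epimerise, and the primary silyl ether should be cleaved by the hot hydroxide in the same operation.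

**Step 11**
Reactants: 18 decalinyl ethanol
Product: 19 (4aR,8aS)-1-(2-iodoethyl)-2,5,5,8a-tetramethyl-3,4,4a,5,6,7,8,8a-octahydronaphthalene
Conditions: I2, PPh3, imidazole, CH2Cl2, 0 °C → rt
Reagents that add atoms: iodine, II
Why: Appel-type iodination: the alkoxyphosphonium ion formed from PPh3/I2 is displaced by iodide in an SN2 reaction at the unhindered primary carbon C12, under conditions too mild to disturb the tetrasubstituted alkene.

**Step 12**
Reactants: 19 decalinyl ethyl iodide; 20 triethyl phosphonoacetate
Product: 21 ethyl 2-(diethoxyphosphoryl)-4-[(4aR,8aS)-2,5,5,8a-tetramethyl-3,4,4a,5,6,7,8,8a-octahydronaphthalen-1-yl]butanoate (both epimers at C2)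
Conditions: 20 (3 equiv), NaH (2.8 equiv), THF–DMF, 0 °C → rt; then 19, 60 °C
Reagents that add atoms: none
Why: SN2 C-alkylation of the sodium salt of a phosphonoacetate by a primary iodide: the soft, weakly basic carbanion, used in excess to suppress dialkylation, should substitute and not eliminate, and the new centre at C13 disappears in step 15.

**Step 13**
Reactants: 22 propargyl alcohol; 23 tributyltin hydride
Product: 24 (E)-3-(tributylstannyl)prop-2-en-1-ol
Conditions: AIBN (cat.), neat, 80 °C
Reagents that add atoms: none
Why: Radical hydrostannation of a terminal alkyne: the stannyl radical adds to the terminal carbon, and reversible addition of stannyl radicals to the products equilibrates them towards the (E)-vinylstannane, which is separated from the minor (Z) and internal isomers.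

**Step 14**
Reactants: 24 (E)-3-(tributylstannyl)prop-2-en-1-ol
Product: 25 (E)-3-(tributylstannyl)prop-2-enal
Conditions: MnO2 (activated, excess), CH2Cl2, rt
Reagents that add atoms: none
Why: Manganese dioxide oxidation of an allylic alcohol to the enal, under neutral conditions in which the vinyl–tin bond and the E geometry should persist.

**Step 15**
Reactants: 21 alkylated phosphonoacetate; 25 (E)-3-(tributylstannyl)prop-2-enal
Product: 26 ethyl (2E,4E)-2-{2-[(4aR,8aS)-2,5,5,8a-tetramethyl-3,4,4a,5,6,7,8,8a-octahydronaphthalen-1-yl]ethyl}-5-(tributylstannyl)penta-2,4-dienoate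
Conditions: NaH, THF, 0 °C; then 25, 0 °C → rt
Reagents that add atoms: none
Why: Horner–Wadsworth–Emmons olefination: the α-alkylated phosphonoacetate anion adds reversibly to the enal and the lower-energy oxaphosphetane collapses to the alkene with the ester trans to C15, that is the 2E dienoate with C12 cis to C15 as in the target, while the (E)-vinylstannane is untouched and any minor 2Z isomer is removed by chromatography.

**Step 16**
Reactants: 26 stannyl dienoate
Product: 27 (2E,4E)-2-{2-[(4aR,8aS)-2,5,5,8a-tetramethyl-3,4,4a,5,6,7,8,8a-octahydronaphthalen-1-yl]ethyl}-5-(tributylstannyl)penta-2,4-dien-1-ol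
Conditions: DIBAL-H (2.5 equiv), CH2Cl2, −78 °C; aq Rochelle salt
Reagents that add atoms: none
Why: DIBAL-H reduction of the conjugated ester to the allylic alcohol at −78 °C, placed before the lactone is introduced so that no ester/lactone selectivity is needed, with the vinylstannane and the alkenes inert to the hydride.

**Step 17**
Reactants: 27 stannyl dienol; 28 4-bromofuran-2(5H)-one
Product: 29 4-[(1E,3E)-4-(hydroxymethyl)-6-[(4aR,8aS)-2,5,5,8a-tetramethyl-3,4,4a,5,6,7,8,8a-octahydronaphthalen-1-yl]hexa-1,3-dien-1-yl]furan-2(5H)-one (target)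
Conditions: Pd2(dba)3 (5 mol %), AsPh3 (20 mol %), CuI (10 mol %), NMP, rt, dark
Reagents that add atoms: none
Why: Stille cross-coupling: oxidative addition of Pd(0) to the β-bromo butenolide, transmetallation of the dienylstannane with retention of its E geometry and reductive elimination join C16 to C4 of the butenolide under neutral conditions that tolerate the free allylic alcohol and the base-sensitive lactone.

**Compound list**

1 | 2,4,6-trimethylphenol (mesitol) | Cc1cc(C)c(O)c(C)c1 | starting material
2 | 3-bromo-2,4,6-trimethylphenol | Cc1cc(C)c(Br)c(C)c1O | intermediate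
3 | ethylene oxide (oxirane) | C1CO1 | starting material
4 | lithium 3-lithio-2,4,6-trimethylphenolate (not isolated) | [Li]Oc1c(C)cc(C)c([Li])c1C | intermediate
5 | 3-(2-hydroxyethyl)-2,4,6-trimethylphenol | Cc1cc(C)c(CCO)c(C)c1O | intermediate
6 | 3-[2-(tert-butyldimethylsilyloxy)ethyl]-2,4,6-trimethylphenol | Cc1cc(C)c(CCO[Si](C)(C)C(C)(C)C)c(C)c1O | intermediate
7 | 3-[2-(tert-butyldimethylsilyloxy)ethyl]-2,4,6,6-tetramethylcyclohexa-2,4-dien-1-one | CC1=CC(C)(C)C(=O)C(C)=C1CCO[Si](C)(C)C(C)(C)C | intermediate
8 | phenyl vinyl sulfone | C=CS(=O)(=O)c1ccccc1 | starting material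
9 | 7-(phenylsulfonyl)-6-[2-(tert-butyldimethylsilyloxy)ethyl]-1,3,3,5-tetramethylbicyclo[2.2.2]oct-5-en-2-one (racemic; sulfonyl epimers, the 8-sulfonyl regioisomer may accompany it) | O=C1C(C)(C)C2CC(S(=O)(=O)c3ccccc3)C1(C)C(CCO[Si](C)(C)C(C)(C)C)=C2C | intermediate
10 | racemic 6-[2-(tert-butyldimethylsilyloxy)ethyl]-1,3,3,5-tetramethylbicyclo[2.2.2]oct-5-en-2-one | O=C1C(C)(C)C2CCC1(C)C(CCO[Si](C)(C)C(C)(C)C)=C2C | intermediate
11 | (1R,4S)-6-[2-(tert-butyldimethylsilyloxy)ethyl]-1,3,3,5-tetramethylbicyclo[2.2.2]oct-5-en-2-one | O=C1C(C)(C)[C@H]2CC[C@]1(C)C(CCO[Si](C)(C)C(C)(C)C)=C2C | intermediate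
12 | vinylmagnesium bromide | C=C[Mg]Br | starting material
13 | (1R,2S,4S)-2-ethenyl-6-[2-(tert-butyldimethylsilyloxy)ethyl]-1,3,3,5-tetramethylbicyclo[2.2.2]oct-5-en-2-ol, vinyl syn to the C5=C6 bridge | C=C[C@]1(O)C(C)(C)[C@H]2CC[C@]1(C)C(CCO[Si](C)(C)C(C)(C)C)=C2C | intermediate
14 | potassium alkoxide of 13 (not isolated) | [K+].C=C[C@]1([O-])C(C)(C)[C@H]2CC[C@]1(C)C(CCO[Si](C)(C)C(C)(C)C)=C2C | intermediate
15 | potassium C2=C3 enolate of 16 (not isolated) | [K+].CC1=C(CCO[Si](C)(C)C(C)(C)C)[C@@]2(C)CC=C([O-])C(C)(C)[C@H]2CC1 | intermediate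
16 | (4aS,8aS)-5-[2-(tert-butyldimethylsilyloxy)ethyl]-1,1,4a,6-tetramethyl-3,4,4a,7,8,8a-hexahydronaphthalen-2(1H)-one, cis-fused | CC1=C(CCO[Si](C)(C)C(C)(C)C)[C@@]2(C)CCC(=O)C(C)(C)[C@H]2CC1 | intermediate
17 | hydrazone of 16 (not isolated) | CC1=C(CCO[Si](C)(C)C(C)(C)C)[C@@]2(C)CCC(=NN)C(C)(C)[C@H]2CC1 | intermediate
18 | 2-[(4aR,8aS)-2,5,5,8a-tetramethyl-3,4,4a,5,6,7,8,8a-octahydronaphthalen-1-yl]ethan-1-ol | CC1=C(CCO)[C@@]2(C)CCCC(C)(C)[C@H]2CC1 | intermediate
19 | (4aR,8aS)-1-(2-iodoethyl)-2,5,5,8a-tetramethyl-3,4,4a,5,6,7,8,8a-octahydronaphthalene | CC1=C(CCI)[C@@]2(C)CCCC(C)(C)[C@H]2CC1 | intermediate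
20 | triethyl phosphonoacetate | CCOC(=O)CP(=O)(OCC)OCC | starting material
21 | ethyl 2-(diethoxyphosphoryl)-4-[(4aR,8aS)-2,5,5,8a-tetramethyl-3,4,4a,5,6,7,8,8a-octahydronaphthalen-1-yl]butanoate, both epimers at C2 | CC1=C(CCC(C(=O)OCC)P(=O)(OCC)OCC)[C@@]2(C)CCCC(C)(C)[C@H]2CC1 | intermediate
22 | propargyl alcohol (prop-2-yn-1-ol) | C#CCO | starting material
23 | tributyltin hydride | CCCC[SnH](CCCC)CCCC | starting material
24 | (E)-3-(tributylstannyl)prop-2-en-1-ol | CCCC[Sn](CCCC)(CCCC)/C=C/CO | intermediate
25 | (E)-3-(tributylstannyl)prop-2-enal | CCCC[Sn](CCCC)(CCCC)/C=C/C=O | intermediate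
26 | ethyl (2E,4E)-2-{2-[(4aR,8aS)-2,5,5,8a-tetramethyl-3,4,4a,5,6,7,8,8a-octahydronaphthalen-1-yl]ethyl}-5-(tributylstannyl)penta-2,4-dienoate | CC1=C(CC/C(=C\C=C\[Sn](CCCC)(CCCC)CCCC)C(=O)OCC)[C@@]2(C)CCCC(C)(C)[C@H]2CC1 | intermediate
27 | (2E,4E)-2-{2-[(4aR,8aS)-2,5,5,8a-tetramethyl-3,4,4a,5,6,7,8,8a-octahydronaphthalen-1-yl]ethyl}-5-(tributylstannyl)penta-2,4-dien-1-ol | CC1=C(CC/C(=C\C=C\[Sn](CCCC)(CCCC)CCCC)CO)[C@@]2(C)CCCC(C)(C)[C@H]2CC1 | intermediate
28 | 4-bromofuran-2(5H)-one | BrC1=CC(=O)OC1 | starting material
29 | 4-[(1E,3E)-4-(hydroxymethyl)-6-[(4aR,8aS)-2,5,5,8a-tetramethyl-3,4,4a,5,6,7,8,8a-octahydronaphthalen-1-yl]hexa-1,3-dien-1-yl]furan-2(5H)-one | CC1=C(CC/C(=C\C=C\C2=CC(=O)OC2)CO)[C@@]2(C)CCCC(C)(C)[C@H]2CC1 | target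

**Step count**

Total step count: 17. Longest linear sequence: 15 steps (steps 1–12 and 15–17, from mesitol); steps 13–14 form a two-step side branch.

**Steps most likely to fail**

1. Step 9 (key step). The alkoxide may cleave heterolytically to a ring-opened allyl anion/enone pair that recombines by a [1,3] shift or does not recombine at all, because bond formation at the methyl-substituted alkene carbon is slowed by crowding. The fallback keeps the same bond reorganisation but removes the oxyanion. Setting out from 13, the tertiary alcohol would be silylated (TMSOTf, Et3N, CH2Cl2, −78 → 0 °C) to the trimethylsilyl ether F1. Thermolysis in a base-washed sealed tube (toluene, about 260 °C) should give, by a neutral siloxy-Cope rearrangement, the trimethylsilyl enol ether F2. Mild hydrolysis of F2 (K2CO3, MeOH, 0 °C), which spares the primary TBS ether, comes back to the route at 16.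

2. Step 4. O-Methylation, or attack at the wrong ring carbons (C2 beside the side chain, or the para carbon C4), may outrun methylation at C6. The fallback delivers the carbon intramolecularly from oxygen to an ortho carbon. Setting out from 6, the phenol would be converted with the dimethyl sulfide–N-chlorosuccinimide adduct (CH2Cl2, −25 °C) and then Et3N into an aryloxysulfonium ylide. Its [2,3]-sigmatropic shift cannot give an ether or a para product, and should give the 6-methyl-6-(methylthiomethyl) dienone F3, with the less crowded ortho carbon C6 again preferred. Cycloaddition of F3 with 8 under the conditions of step 5 gives the cycloadduct F4. Raney nickel hydrogenolysis of its C–S(methyl) bond (EtOH, rt) turns the CH2SMe group into the second methyl and comes back to the route at 9.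

3. Step 8. Addition to a carbonyl flanked by two quaternary carbons may be slow, and the C6 side chain narrows the alkene-side approach, so facial selectivity may erode. The fallback uses a slimmer nucleophile and a later reduction. Setting out from 11, CeCl3-promoted addition of ethynylmagnesium bromide (THF, −78 → 0 °C) should give the ethynyl carbinol F5 with the alkynyl group syn to the C5=C6 bridge. Semihydrogenation of F5 (H2, Lindlar catalyst, quinoline, EtOAc), which leaves the tetrasubstituted alkene alone, comes back to the route at 13.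

**Further compounds**

F1 | step 9 | trimethylsilyl ether of 13 | C=C[C@]1(O[Si](C)(C)C)C(C)(C)[C@H]2CC[C@]1(C)C(CCO[Si](C)(C)C(C)(C)C)=C2C
F2 | step 9 | trimethylsilyl enol ether (C2=C3) of 16 | CC1=C(CCO[Si](C)(C)C(C)(C)C)[C@@]2(C)CC=C(O[Si](C)(C)C)C(C)(C)[C@H]2CC1
F3 | step 4 | 3-[2-(tert-butyldimethylsilyloxy)ethyl]-2,4,6-trimethyl-6-[(methylsulfanyl)methyl]cyclohexa-2,4-dien-1-one (racemic) | CC1=CC(C)(CSC)C(=O)C(C)=C1CCO[Si](C)(C)C(C)(C)C
F4 | step 4 | 3-[(methylsulfanyl)methyl]-7-(phenylsulfonyl)-6-[2-(tert-butyldimethylsilyloxy)ethyl]-1,3,5-trimethylbicyclo[2.2.2]oct-5-en-2-one (racemic isomer mixture) | O=C1C(C)(CSC)C2CC(S(=O)(=O)c3ccccc3)C1(C)C(CCO[Si](C)(C)C(C)(C)C)=C2C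
F5 | step 8 | (1R,2S,4S)-2-ethynyl-6-[2-(tert-butyldimethylsilyloxy)ethyl]-1,3,3,5-tetramethylbicyclo[2.2.2]oct-5-en-2-ol | C#C[C@]1(O)C(C)(C)[C@H]2CC[C@]1(C)C(CCO[Si](C)(C)C(C)(C)C)=C2C
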